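Ring A of chiricanine C is a pentasubstituted resorcinol monomethyl ether: prenyl at C2 between the C1 methoxyl and the C3 hydroxyl, hydrogen at C4, styryl at C5 and prenyl at C6. This map matches a cyclobutenone–ynol ether benzannulation, so ring A is cut at C3–C2, C1–C6 and C3–C4 into 2-prenyl-3-[(E)-styryl]cyclobut-2-enone and the methyl ynol ether of a prenylated acetylene. One thermal operation assembles the fully substituted arene with phenol and methyl ether already differentiated, without protecting groups. The same ynol ether, made in one step, is also the source of the cyclobutenone, so the whole route needs five steps.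

Key step: step 5

Remark: ring A is numbered C1 (OMe), C2 (prenyl), C3 (OH), C4 (H), C5 (styryl), C6 (prenyl); the β-bromostyrene is taken as the geometrically pure (E)-isomer.

Step 1
Reactants: 1 chloroacetaldehyde dimethyl acetal; 2 prenyl bromide
Product: 4 1-methoxy-5-methylhex-4-en-1-yne, via sodium methoxyacetylide 3 (not isolated)
Conditions: NaNH2 (3.0 equiv), liq. NH3, −33 °C; then 2 (1.0 equiv) in Et2O, −50 → −33 °C; NH3 evaporated, cold aq. NH4Cl, pentane
Reagents that add atoms: none
Why: Three equivalents of NaNH2 take the chloroacetal through two eliminations (loss of methanol, then of HCl) and a deprotonation to sodium methoxyacetylide, which is C-alkylated by the primary allylic bromide at its unhindered CH2 terminus (SN2 acetylide alkylation in liquid ammonia), the exact amide charge leaving no strong base that could isomerise the skipped enyne.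

Step 2
Reactants: 4 1-methoxy-5-methylhex-4-en-1-yne; 5 trichloroacetyl chloride
Product: 7 4,4-dichloro-3-methoxy-2-(3-methylbut-2-en-1-yl)cyclobut-2-en-1-one, via dichloroketene 6 (not isolated)
Conditions: 5 (1.2 equiv, slow addition), Zn–Cu couple, DME, Et2O, 0 °C → rt
Reagents that add atoms: none
Why: Dichloroketene, released by zinc dechlorination of the acid chloride while DME ties up ZnCl2, undergoes a regioselective (2+2) ketene–alkyne cycloaddition in which its carbonyl carbon bonds to the nucleophilic oxygen-free carbon of the ynol ether, and the electron-rich alkyne should react far faster than the trisubstituted prenyl alkene when the ketene precursor is kept near stoichiometric.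

Step 3
Reactants: 7 4,4-dichloro-3-methoxy-2-(3-methylbut-2-en-1-yl)cyclobut-2-en-1-one
Product: 8 3-methoxy-2-(3-methylbut-2-en-1-yl)cyclobut-2-en-1-one
Conditions: Zn dust, AcOH, TMEDA, MeOH, 0 °C → rt
Reagents that add atoms: none
Why: Zinc in buffered acetic acid removes both chlorines α to the carbonyl through zinc enolates (reductive dehalogenation of an α,α-dichloroketone), while the TMEDA buffer and methanol as solvent keep the vinylogous methyl ester from hydrolysis or ether exchange and the prenyl alkene is inert.

Step 4
Reactants: 8 3-methoxy-2-(3-methylbut-2-en-1-yl)cyclobut-2-en-1-one; 9 (E)-β-bromostyrene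
Product: 13 2-(3-methylbut-2-en-1-yl)-3-[(E)-2-phenylethenyl]cyclobut-2-en-1-one, via (E)-styryllithium 10 (not isolated), via lithium cyclobutenolate 11 (not isolated), via cyclobutenol 12 (not isolated)
Conditions: 9, t-BuLi (2 equiv per 9), Et2O, −78 °C; then 8 in THF, −78 °C; then 1 M aq. HCl, 0 °C
Reagents that add atoms: water, O
Why: Bromine–lithium exchange at −78 °C gives configurationally stable (E)-styryllithium, which adds 1,2 to the carbonyl of the vinylogous ester (deprotonation at the ring CH2 would create an antiaromatic cyclobutadienolate), and dilute acid then ionises the doubly allylic carbinol and hydrolyses the methoxy-stabilised cation to the transposed enone (Stork–Danheiser transposition), erasing the racemic carbinol stereocentre of 11 and 12.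

Step 5
Reactants: 13 2-(3-methylbut-2-en-1-yl)-3-[(E)-2-phenylethenyl]cyclobut-2-en-1-one; 4 1-methoxy-5-methylhex-4-en-1-yne
Product: 18 chiricanine C, via vinylketene 14 (not isolated), via vinylcyclobutenone 15 (not isolated), via dienylketene 16 (not isolated), via cyclohexadienone 17 (not isolated)
Conditions: 4 (2.0 equiv), degassed toluene, 80 °C then 110 °C, sealed tube; then K2CO3, MeOH, rt; aq. NH4Cl work-up
Reagents that add atoms: none
Why: Danheiser benzannulation: thermal four-electron ring opening of 13 gives vinylketene 14, whose ketene C=C adds to the ynol ether in a (2+2) cycloaddition (bonds C3–C2 and C6–C1) to give 15, which reopens to dienylketene 16 and closes by a thermal disrotatory 6π electrocyclisation (bond C3–C4) to dienone 17, and enolisation gives the phenol. The closest known reaction type is exactly this annulation of cyclobutenones with alkoxyalkynes to resorcinol monoethers, and all atoms of 13 and 4 end in 18. Ring A is the only ring closed, as a six-membered carbocycle formed in the 6π step between the ketene carbon C3 and the methylene terminus C4, and aromatisation makes the cascade irreversible. No stereocentre is created in 18; the quaternary centre of 15 is racemic and transient, and the (E)-styryl geometry is never touched. The regiochemistry needed is secured by the polarisation of the methoxyalkyne, whose oxygen-free carbon is the nucleophile toward the ketene carbonyl carbon, so that the methoxyl lands at C1 meta to the hydroxyl with the alkyne prenyl at C2 between them. Chemoselectivity rests on the styryl group being cross-conjugated in 14 and 16 (no six-electron closure through it), on the prenyl alkenes being poor ketenophiles, on an excess of the methyl ynol ether, which cannot fragment by retro-ene reaction, to outrun ketene dimerisation, and on the K2CO3/MeOH finish, which cleaves any aryl ester formed from 18 and 14.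

Compound list
1 | chloroacetaldehyde dimethyl acetal (2-chloro-1,1-dimethoxyethane) | COC(CCl)OC | starting material
2 | prenyl bromide (1-bromo-3-methylbut-2-ene) | CC(C)=CCBr | starting material
3 | sodium methoxyacetylide (not isolated) | [Na]C#COC | intermediate
4 | 1-methoxy-5-methylhex-4-en-1-yne | COC#CCC=C(C)C | intermediate
5 | trichloroacetyl chloride | O=C(Cl)C(Cl)(Cl)Cl | starting material
6 | dichloroketene (not isolated) | O=C=C(Cl)Cl | intermediate
7 | 4,4-dichloro-3-methoxy-2-(3-methylbut-2-en-1-yl)cyclobut-2-en-1-one | COC1=C(CC=C(C)C)C(=O)C1(Cl)Cl | intermediate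
8 | 3-methoxy-2-(3-methylbut-2-en-1-yl)cyclobut-2-en-1-one | COC1=C(CC=C(C)C)C(=O)C1 | intermediate
9 | (E)-β-bromostyrene [(E)-(2-bromoethenyl)benzene] | Br/C=C/c1ccccc1 | starting material
10 | (E)-styryllithium [(E)-2-phenylethenyllithium] (not isolated) | [Li]/C=C/c1ccccc1 | intermediate
11 | lithium 3-methoxy-2-(3-methylbut-2-en-1-yl)-1-[(E)-2-phenylethenyl]cyclobut-2-en-1-olate, racemic (not isolated) | [Li+].[O-]C1(/C=C/c2ccccc2)CC(OC)=C1CC=C(C)C | intermediate
12 | 3-methoxy-2-(3-methylbut-2-en-1-yl)-1-[(E)-2-phenylethenyl]cyclobut-2-en-1-ol, racemic (not isolated) | OC1(/C=C/c2ccccc2)CC(OC)=C1CC=C(C)C | intermediate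
13 | 2-(3-methylbut-2-en-1-yl)-3-[(E)-2-phenylethenyl]cyclobut-2-en-1-one | O=C1CC(/C=C/c2ccccc2)=C1CC=C(C)C | intermediate
14 | vinylketene, (4E)-3-methylidene-2-(3-methylbut-2-en-1-yl)-5-phenylpenta-1,4-dien-1-one (not isolated) | O=C=C(CC=C(C)C)C(=C)/C=C/c1ccccc1 | intermediate
15 | vinylcyclobutenone, 3-methoxy-2,4-bis(3-methylbut-2-en-1-yl)-4-[(3E)-4-phenylbuta-1,3-dien-2-yl]cyclobut-2-en-1-one, racemic (not isolated) | COC1=C(CC=C(C)C)C(=O)C1(CC=C(C)C)C(=C)/C=C/c2ccccc2 | intermediate
16 | dienylketene, (3E,6E)-3-methoxy-5-methylidene-2,4-bis(3-methylbut-2-en-1-yl)-7-phenylhepta-1,3,6-trien-1-one (not isolated) | O=C=C(CC=C(C)C)/C(OC)=C(CC=C(C)C)\C(=C)/C=C/c1ccccc1 | intermediate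
17 | cyclohexadienone, 3-methoxy-2,4-bis(3-methylbut-2-en-1-yl)-5-[(E)-2-phenylethenyl]cyclohexa-2,4-dien-1-one (not isolated) | COC1=C(CC=C(C)C)C(=O)CC(/C=C/c2ccccc2)=C1CC=C(C)C | intermediate
18 | chiricanine C, 3-methoxy-2,4-bis(3-methylbut-2-en-1-yl)-5-[(E)-2-phenylethenyl]phenol | COc1c(CC=C(C)C)c(O)cc(/C=C/c2ccccc2)c1CC=C(C)C | target

Total step count: 5. Longest linear sequence: 5 steps (1 → 4 → 7 → 8 → 13 → 18); compound 4 enters twice, in step 2 and again in step 5.

Steps most likely to fail

Step 5. The vinylketene may be consumed by dimerisation or by acylating the product phenol faster than the methoxyalkyne traps it, or the ynol ether may degrade during the long heating. The fallback sets out from 13 and comes back at 18. The methoxyalkyne is replaced by a silyl ynol ether, the most ketenophilic partner for this annulation. Triisopropyl[(5-methylhex-4-en-1-yn-1-yl)oxy]silane F1 would be made from commercial ethyl 4-methylpent-3-enoate by the Kowalski ester homologation sequence (CH2Br2, LiTMP, then n-BuLi, −78 °C → rt), with the lithium ynolate trapped by TIPSCl. Heating 13 with F1 in toluene at 80 °C should give 2,4-bis(3-methylbut-2-en-1-yl)-5-[(E)-2-phenylethenyl]-3-[(triisopropylsilyl)oxy]phenol F2. Its free C3 hydroxyl would be acylated (PivCl, pyridine, DMAP) to 2,4-bis(3-methylbut-2-en-1-yl)-5-[(E)-2-phenylethenyl]-3-[(triisopropylsilyl)oxy]phenyl pivalate F3. One-pot desilylation and O-methylation (TBAF, MeI, THF) should then give 3-methoxy-2,4-bis(3-methylbut-2-en-1-yl)-5-[(E)-2-phenylethenyl]phenyl pivalate F4, and KOH in aqueous MeOH would free the C3 phenol to give 18.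

Step 2. Dichloroketene may also add to the prenyl alkene, or ZnCl2 may hydrate or oligomerise the acid-sensitive ynol ether. The fallback sets out from 4 and comes back at 8, so it also replaces step 3. Ketene F5, generated by pyrolysis of acetone in a ketene lamp, would be passed into a solution of 4 in CH2Cl2 at 0 °C. The parent ketene adds to alkoxyalkynes but not to unactivated trisubstituted alkenes, and the cycloadduct is 8 itself. Neither a Lewis acid nor a dechlorination is then involved.

Step 1. In liquid ammonia the allylic bromide may be lost by ammonolysis or by reaction with methoxide, or residual amide may isomerise the doubly activated CH2 of the skipped enyne to an allene or a conjugated enyne. The fallback sets out from 1 and comes back at 4, and it separates acetylide formation from alkylation. After the NaNH2/NH3 elimination the mixture would be quenched with brine and the volatile methoxyacetylene F6 distilled into cold THF. Deprotonation with n-BuLi at −78 °C would give amine-free lithium methoxyacetylide F7, which would be alkylated with 2 in THF/DMPU (with catalytic CuBr·SMe2 if the alkylation is slow) to give 4.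

Further compounds
F1 | step 5 | triisopropyl[(5-methylhex-4-en-1-yn-1-yl)oxy]silane | CC(C)=CCC#CO[Si](C(C)C)(C(C)C)C(C)C
F2 | step 5 | 2,4-bis(3-methylbut-2-en-1-yl)-5-[(E)-2-phenylethenyl]-3-[(triisopropylsilyl)oxy]phenol | CC(C)[Si](Oc1c(CC=C(C)C)c(O)cc(/C=C/c2ccccc2)c1CC=C(C)C)(C(C)C)C(C)C
F3 | step 5 | 2,4-bis(3-methylbut-2-en-1-yl)-5-[(E)-2-phenylethenyl]-3-[(triisopropylsilyl)oxy]phenyl pivalate | CC(C)(C)C(=O)Oc1cc(/C=C/c2ccccc2)c(CC=C(C)C)c(O[Si](C(C)C)(C(C)C)C(C)C)c1CC=C(C)C
F4 | step 5 | 3-methoxy-2,4-bis(3-methylbut-2-en-1-yl)-5-[(E)-2-phenylethenyl]phenyl pivalate | COc1c(CC=C(C)C)c(OC(=O)C(C)(C)C)cc(/C=C/c2ccccc2)c1CC=C(C)C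
F5 | step 2 | ketene | C=C=O
F6 | step 1 | methoxyacetylene | COC#C
F7 | step 1 | lithium methoxyacetylide | [Li]C#COC
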